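**Retrosynthetic overview**

1. The target is read as fisetinidol-(4α→6)-catechin (upper unit rings A, C, B; lower unit rings D, F, E). The last C–C disconnection is the interflavan bond C4(upper)–C6(ring D): Friedel–Crafts attack of a C8-brominated, benzylated catechin on a 3-O-acetyl fisetinidol C4 cation made from (+)-fustin, which supplies rings A, C, B and the upper C2/C3 centres.
2. The catechin unit is built from scratch, and its pyran ring F is the only ring formed in the route. It is closed at C2–C3 by a one-flask titanium-mediated carbonyl–olefin metathesis of an aryl ester that carries an ortho allyl group.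
3. Enabling feature: in ring F, C2 carries only the ring oxygen O1 and ring E besides C3. At the enol ether level (C2=C3) it is therefore the carbonyl carbon of a ring D aryl 3,4-dioxygenated benzoate, while C4 and C3 are the first two carbons of an allyl group that a Claisen rearrangement places ortho to O1 on the phloroglucinol ring D.
4. The C2=C3 enol ether is the oxidation level from which one syn hydroboration–oxidation installs the 3-OH and both stereocentres of ring F (2,3-trans, 2R,3S).
5. Order: rings D and E purchased → ring F (step 4) → C2/C3 stereocentres (step 5) → C8 bromine block (step 6) → union with the fustin-derived rings A/C/B (step 10) → deacetylation and hydrogenolysis.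

Key step: step 4

Remark: the upper unit is (2R,3S,4S) all-trans and the lower unit (2R,3S)-trans; (+)-fustin, 3,5-bis(benzyloxy)phenol and 3,4-bis(benzyloxy)benzoic acid are taken as purchasable, fustin as the single (2R,3R) enantiomer.

**Route**

Step 1
Reactants: 1 3,5-bis(benzyloxy)phenol
Product: 2 1-(allyloxy)-3,5-bis(benzyloxy)benzene
Conditions: allyl bromide, K2CO3, acetone, reflux
Reagents that add atoms: allyl bromide, C=CCBr
Why: Williamson O-allylation of the only free phenol under mild carbonate conditions should be clean, and no stereocentre is formed.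

Step 2
Reactants: 2 1-(allyloxy)-3,5-bis(benzyloxy)benzene
Product: 3 2-allyl-3,5-bis(benzyloxy)phenol
Conditions: N,N-diethylaniline, 190 °C, sealed vessel
Reagents that add atoms: none
Why: The aromatic Claisen rearrangement ([3,3]-sigmatropic shift, then tautomerization) should deliver the allyl group to one of the two equivalent ortho positions, so that the future C4 and C3 stand next to the future ring oxygen O1, and no stereocentre is formed.

Step 3
Reactants: 3 2-allyl-3,5-bis(benzyloxy)phenol; 4 3,4-bis(benzyloxy)benzoic acid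
Product: 5 2-allyl-3,5-bis(benzyloxy)phenyl 3,4-bis(benzyloxy)benzoate
Conditions: DCC, DMAP (cat.), CH2Cl2, 0 °C → rt
Reagents that add atoms: none
Why: Steglich esterification should join the ring D phenol oxygen (future O1) to the carboxyl carbon (future C2) that already carries ring E, and no stereocentre is formed.

Step 4
Reactants: 5 2-allyl-3,5-bis(benzyloxy)phenyl 3,4-bis(benzyloxy)benzoate
Product: 7 5,7-bis(benzyloxy)-2-[3,4-bis(benzyloxy)phenyl]-4H-chromene (tetra-O-benzylflav-2-ene), via vinyl ether diene 6 (not isolated)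
Conditions: Cp2Ti(μ-Cl)(μ-CH2)AlMe2 (4 equiv), pyridine (cat.), THF, 0 → 25 °C, then reflux; aq. NaOH, basic Al2O3
Reagents that add atoms: none
Why: The Tebbe reagent releases Cp2Ti=CH2, which first methylenates the aryl ester carbonyl through an oxatitanacyclobutane to give the 1-aryl-1-aryloxyethene 6, and on heating a further equivalent exchanges with the terminal allyl alkene (titanacyclobutane, loss of ethylene) to a titanium alkylidene on C3 that adds across the enol ether double bond and cycloreverts, forming the C2=C3 bond and regenerating Cp2Ti=CH2. The closest known reaction type is the one-flask Tebbe olefination/ring-closing metathesis of olefinic esters to six- and seven-membered cyclic enol ethers, together with the methylenation of aryl benzoates and the ring-closing metathesis of the resulting aryl vinyl ethers to 2-substituted 4H-chromenes. Ring F is closed as a six-membered ring by ring-closing metathesis of a 1,7-diene unit (enol ether alkene plus allyl alkene) in which four of the six ring atoms (O1, C8a, C4a, C4) are already held in place by the planar ring D, so cyclization should outrun oligomerization. No stereocentre is formed; the step delivers C2 and C3 as a trisubstituted endocyclic enol ether whose two faces are differentiated in step 5. The selectivity needed is olefination of the single ester carbonyl and ring closure onto its vinyl ether carbon without double-bond migration to the 2H-chromene or hydrolysis, which the substrate secures by having no other carbonyl group and only inert benzyl ethers, supported by a base-buffered treatment (pyridine, aqueous NaOH, basic alumina) of the acid-sensitive product.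

Step 5
Reactants: 7 5,7-bis(benzyloxy)-2-[3,4-bis(benzyloxy)phenyl]-4H-chromene
Product: 9 (2R,3S)-5,7,3',4'-tetra-O-benzylcatechin, via flavan-3-yl(isopinocampheyl)borane 8 (not isolated)
Conditions: IpcBH2 [from (+)-α-pinene], THF, −25 → 0 °C; then NaOH, H2O2, 0 °C → rt
Reagents that add atoms: hydrogen peroxide, OO
Why: In this asymmetric hydroboration–oxidation boron should add to C3 (the enol ether β-carbon, remote from the aryl group) and hydrogen to C2 on the same face, so that oxidation with retention gives the 2,3-trans alcohol, and the reagent enantiomer derived from (+)-α-pinene is chosen because, in the established model for 1-arylcycloalkenes, it attacks the alkene face that corresponds to the (2R,3S) product.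

Step 6
Reactants: 9 (2R,3S)-5,7,3',4'-tetra-O-benzylcatechin
Product: 10 (2R,3S)-8-bromo-5,7,3',4'-tetra-O-benzylcatechin
Conditions: NBS, CH2Cl2, −78 → 0 °C
Reagents that add atoms: N-bromosuccinimide, O=C1CCC(=O)N1Br
Why: Electrophilic aromatic bromination should take place at C8, the more accessible of the two free positions of the phloroglucinol-type ring D in tetra-O-benzyl flavan-3-ols, which leaves C6 as the only nucleophilic site of ring D and touches no stereocentre.

Step 7
Reactants: 11 (+)-fustin, (2R,3R)-3,7,3',4'-tetrahydroxyflavanone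
Product: 12 (2R,3R)-7,3',4'-tri-O-benzylfustin
Conditions: BnBr, K2CO3, DMF, rt, Ar
Reagents that add atoms: benzyl bromide, BrCc1ccccc1
Why: Williamson O-benzylation of the three phenols with a weak base at room temperature under argon should leave the secondary alcohol and the C2/C3 stereocentres of the dihydroflavonol untouched, and no stereocentre is formed.

Step 8
Reactants: 12 (2R,3R)-7,3',4'-tri-O-benzylfustin
Product: 13 (2R,3S,4R)-7,3',4'-tris(benzyloxy)flavan-3,4-diol (2,3-trans-3,4-trans)
Conditions: NaBH4, THF–EtOH, 0 °C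
Reagents that add atoms: none
Why: Borohydride reduction of the 2,3-trans dihydroflavonol carbonyl should give mainly the 3,4-trans diol (4R), and the C4 configuration is of no consequence because C4 is ionized in step 10.

Step 9
Reactants: 13 (2R,3S,4R)-7,3',4'-tris(benzyloxy)flavan-3,4-diol
Product: 14 (2R,3R,4R)-3,4-di-O-acetyl-7,3',4'-tris(benzyloxy)flavan-3,4-diol
Conditions: Ac2O, pyridine, DMAP (cat.), rt
Reagents that add atoms: acetic anhydride, CC(=O)OC(C)=O
Why: Acylation of both secondary alcohols should install a benzylic leaving group at C4 and a participating ester at C3 without changing any stereocentre.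

Step 10
Reactants: 14 (2R,3R,4R)-3,4-di-O-acetyl-7,3',4'-tris(benzyloxy)flavan-3,4-diol; 10 (2R,3S)-8-bromo-5,7,3',4'-tetra-O-benzylcatechin (1.5 equiv)
Product: 16 3-O-acetyl-7,3',4'-tri-O-benzylfisetinidol-(4α→6)-8-bromo-5,7,3',4'-tetra-O-benzylcatechin, via acetoxonium triflate 15 (not isolated)
Conditions: Me3SiOTf (0.3 equiv), CH2Cl2, −78 → −40 °C; then aq. NaHCO3
Reagents that add atoms: none
Why: In this Lewis-acid promoted Friedel–Crafts alkylation, ionization of the C4 acetate should give a 2,4-dialkoxybenzyl cation that the 3-O-acetyl group captures as a cis-fused dioxolanylium ion on the face of the 3-oxygen, so that C6 of ring D, the only free position of the most electron-rich ring, opens it from the opposite face and sets the 3,4-trans (4α, 4S) configuration.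

Step 11
Reactants: 16 3-O-acetyl-7,3',4'-tri-O-benzylfisetinidol-(4α→6)-8-bromo-5,7,3',4'-tetra-O-benzylcatechin
Product: 17 7,3',4'-tri-O-benzylfisetinidol-(4α→6)-8-bromo-5,7,3',4'-tetra-O-benzylcatechin
Conditions: K2CO3 (cat.), MeOH–THF, rt
Reagents that add atoms: none
Why: Base-catalysed transesterification with methanol should remove the acetate without touching the benzyl ethers, the aryl bromide or any stereocentre.

Step 12
Reactants: 17 7,3',4'-tri-O-benzylfisetinidol-(4α→6)-8-bromo-5,7,3',4'-tetra-O-benzylcatechin
Product: 18 fisetinidol-(4α→6)-catechin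
Conditions: H2 (1 atm), Pd(OH)2/C, Et3N, THF–MeOH–H2O, rt
Reagents that add atoms: none
Why: Catalytic hydrogenolysis should cleave the seven benzyl ethers and the aryl C–Br bond, while Et3N buffers the HBr so that the acid-labile interflavan bond and all five stereocentres are kept.

**Compound list**

1 | 3,5-bis(benzyloxy)phenol | Oc1cc(OCc2ccccc2)cc(OCc2ccccc2)c1 | starting material
2 | 1-(allyloxy)-3,5-bis(benzyloxy)benzene | C=CCOc1cc(OCc2ccccc2)cc(OCc2ccccc2)c1 | intermediate
3 | 2-allyl-3,5-bis(benzyloxy)phenol | C=CCc1c(O)cc(OCc2ccccc2)cc1OCc1ccccc1 | intermediate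
4 | 3,4-bis(benzyloxy)benzoic acid | OC(=O)c1ccc(OCc2ccccc2)c(OCc2ccccc2)c1 | starting material
5 | 2-allyl-3,5-bis(benzyloxy)phenyl 3,4-bis(benzyloxy)benzoate | C=CCc1c(OC(=O)c2ccc(OCc3ccccc3)c(OCc3ccccc3)c2)cc(OCc2ccccc2)cc1OCc1ccccc1 | intermediate
6 | 2-allyl-3,5-bis(benzyloxy)phenyl 1-[3,4-bis(benzyloxy)phenyl]vinyl ether (vinyl ether diene, formed in the flask in step 4) | C=CCc1c(OC(=C)c2ccc(OCc3ccccc3)c(OCc3ccccc3)c2)cc(OCc2ccccc2)cc1OCc1ccccc1 | intermediate
7 | 5,7-bis(benzyloxy)-2-[3,4-bis(benzyloxy)phenyl]-4H-chromene (tetra-O-benzylflav-2-ene) | C1(c2ccc(OCc3ccccc3)c(OCc3ccccc3)c2)=CCc2c(OCc3ccccc3)cc(OCc3ccccc3)cc2O1 | intermediate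
8 | [(2S,3S)-5,7,3',4'-tetrakis(benzyloxy)flavan-3-yl](isopinocampheyl)borane, boron on C3 trans to the C2 aryl group (formed in the flask in step 5) | C[C@H]1[C@H](B[C@H]2Cc3c(OCc4ccccc4)cc(OCc4ccccc4)cc3O[C@@H]2c2ccc(OCc3ccccc3)c(OCc3ccccc3)c2)C[C@@H]2C[C@H]1C2(C)C | intermediate
9 | (2R,3S)-5,7,3',4'-tetra-O-benzylcatechin (2,3-trans) | O[C@H]1Cc2c(OCc3ccccc3)cc(OCc3ccccc3)cc2O[C@@H]1c1ccc(OCc2ccccc2)c(OCc2ccccc2)c1 | intermediate
10 | (2R,3S)-8-bromo-5,7,3',4'-tetra-O-benzylcatechin | O[C@H]1Cc2c(OCc3ccccc3)cc(OCc3ccccc3)c(Br)c2O[C@@H]1c1ccc(OCc2ccccc2)c(OCc2ccccc2)c1 | intermediate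
11 | (+)-fustin, (2R,3R)-3,7,3',4'-tetrahydroxyflavanone (2,3-trans) | O=C1c2ccc(O)cc2O[C@H](c2ccc(O)c(O)c2)[C@H]1O | starting material
12 | (2R,3R)-7,3',4'-tri-O-benzylfustin | O=C1c2ccc(OCc3ccccc3)cc2O[C@H](c2ccc(OCc3ccccc3)c(OCc3ccccc3)c2)[C@H]1O | intermediate
13 | (2R,3S,4R)-7,3',4'-tris(benzyloxy)flavan-3,4-diol (2,3-trans-3,4-trans) | O[C@@H]1c2ccc(OCc3ccccc3)cc2O[C@H](c2ccc(OCc3ccccc3)c(OCc3ccccc3)c2)[C@H]1O | intermediate
14 | (2R,3R,4R)-3,4-di-O-acetyl-7,3',4'-tris(benzyloxy)flavan-3,4-diol | CC(=O)O[C@@H]1c2ccc(OCc3ccccc3)cc2O[C@H](c2ccc(OCc3ccccc3)c(OCc3ccccc3)c2)[C@H]1OC(C)=O | intermediate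
15 | 2-methyl-1,3-dioxolan-2-ylium triflate cis-fused across O3/C3 and C4/O4 of the tri-O-benzylfisetinidol unit, on the face of the 3-oxygen (formed in the flask in step 10) | C[C+]1O[C@H]2c3ccc(OCc4ccccc4)cc3O[C@H](c3ccc(OCc4ccccc4)c(OCc4ccccc4)c3)[C@H]2O1.[O-]S(=O)(=O)C(F)(F)F | intermediate
16 | 3-O-acetyl-7,3',4'-tri-O-benzylfisetinidol-(4α→6)-8-bromo-5,7,3',4'-tetra-O-benzylcatechin; upper unit (2R,3S,4S), lower unit (2R,3S) | C(c1ccccc1)Oc1ccc2c(c1)O[C@H](c1ccc(OCc3ccccc3)c(OCc3ccccc3)c1)[C@@H](OC(C)=O)[C@@H]2c1c(OCc3ccccc3)c(Br)c2c(c1OCc1ccccc1)C[C@H](O)[C@@H](c1ccc(OCc3ccccc3)c(OCc3ccccc3)c1)O2 | intermediate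
17 | 7,3',4'-tri-O-benzylfisetinidol-(4α→6)-8-bromo-5,7,3',4'-tetra-O-benzylcatechin; upper unit (2R,3S,4S), lower unit (2R,3S) | C(c1ccccc1)Oc1ccc2c(c1)O[C@H](c1ccc(OCc3ccccc3)c(OCc3ccccc3)c1)[C@@H](O)[C@@H]2c1c(OCc3ccccc3)c(Br)c2c(c1OCc1ccccc1)C[C@H](O)[C@@H](c1ccc(OCc3ccccc3)c(OCc3ccccc3)c1)O2 | intermediate
18 | fisetinidol-(4α→6)-catechin; upper unit (2R,3S,4S), lower unit (2R,3S) | Oc1ccc2c(c1)O[C@H](c1ccc(O)c(O)c1)[C@@H](O)[C@@H]2c1c(O)cc2c(c1O)C[C@H](O)[C@@H](c1ccc(O)c(O)c1)O2 | target

**Step count and risks**

Total step count: 12. Longest linear sequence: 9 steps (steps 1–6, then 10–12, from 3,5-bis(benzyloxy)phenol).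

Steps most likely to fail:

Step 4. The titanium-mediated ring closure may stall at the acyclic vinyl ether, the allyl double bond may migrate into conjugation with ring D during the hot, aluminium-containing stage and so divert the closure, and the electron-rich enol ether may hydrolyse or isomerize on work-up. The fallback sets out from 5 and separates the two events: aluminium-free methylenation with Cp2TiMe2 (toluene, 70 °C) gives the vinyl ether diene 6, which is now isolated by filtration through basic alumina. Ring F is then closed by ruthenium-catalysed ring-closing metathesis with the second-generation Grubbs catalyst RuCl2(=CHPh)(PCy3)(H2IMes) (toluene, 60 °C). The route is rejoined at 7. Ring-closing metathesis of aryl 1-substituted vinyl ethers bearing an ortho allyl group to 2-substituted 4H-chromenes is established chemistry. This fallback makes no compound outside the list (F0).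

Step 5. The hindered chiral borane may discriminate the two faces of a 2-aryl enol ether poorly, and the β-aryloxy borane may undergo β-elimination with opening of ring F before oxidation. The fallback sets out from 7 and gives up reagent control. Hydroboration with BH3·SMe2 (THF, 0 °C; then NaOH, H2O2) should give racemic 2,3-trans-5,7,3',4'-tetra-O-benzylflavan-3-ol F1. Bromination with NBS as in step 6 gives racemic 8-bromo-2,3-trans-5,7,3',4'-tetra-O-benzylflavan-3-ol F2. F2 is coupled with the enantiopure diacetate 14 under the conditions of step 10, so that the fisetinidol unit acts as the resolving element. The coupling should give 16 together with its lower-unit (2S,3R) diastereomer, 3-O-acetyl-7,3',4'-tri-O-benzylfisetinidol-(4α→6)-8-bromo-5,7,3',4'-tetra-O-benzyl-ent-catechin F3, and the two are separated by chromatography. The route is rejoined at 16.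

Step 10. Attack by the doubly flanked, bromine-deactivated C6 may be slow, so that self-condensation of the electrophile through its own ring A competes, and the strong Lewis acid may erode the 4α selectivity by direct capture of the open cation or scramble the new interflavan bond. The fallback sets out from 14 and changes the mode of activation. Exchange of the C4 acetate with benzyl mercaptan (BnSH, BF3·OEt2, CH2Cl2, −20 °C) should give the 3,4-trans thioether (2R,3R,4R)-3-O-acetyl-4-benzylthio-7,3',4'-tris(benzyloxy)flavan-3-ol F4. F4 is then activated thiophilically with AgBF4 (THF, 0 °C) in the presence of excess 10. The cation is released slowly under essentially non-acidic conditions and is still bridged by the 3-O-acetyl group, so the 3,4-trans outcome should be kept. The route is rejoined at 16.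

**Further compounds**

F0 | step 4 | none | none
F1 | step 5 | racemic 2,3-trans-5,7,3',4'-tetra-O-benzylflavan-3-ol (1:1 mixture of the 2R,3S and 2S,3R forms) | O[C@H]1Cc2c(OCc3ccccc3)cc(OCc3ccccc3)cc2O[C@@H]1c1ccc(OCc2ccccc2)c(OCc2ccccc2)c1.O[C@@H]1Cc2c(OCc3ccccc3)cc(OCc3ccccc3)cc2O[C@H]1c1ccc(OCc2ccccc2)c(OCc2ccccc2)c1
F2 | step 5 | racemic 8-bromo-2,3-trans-5,7,3',4'-tetra-O-benzylflavan-3-ol (1:1 mixture of the 2R,3S and 2S,3R forms) | O[C@H]1Cc2c(OCc3ccccc3)cc(OCc3ccccc3)c(Br)c2O[C@@H]1c1ccc(OCc2ccccc2)c(OCc2ccccc2)c1.O[C@@H]1Cc2c(OCc3ccccc3)cc(OCc3ccccc3)c(Br)c2O[C@H]1c1ccc(OCc2ccccc2)c(OCc2ccccc2)c1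
F3 | step 5 | 3-O-acetyl-7,3',4'-tri-O-benzylfisetinidol-(4α→6)-8-bromo-5,7,3',4'-tetra-O-benzyl-ent-catechin; upper unit (2R,3S,4S), lower unit (2S,3R) | C(c1ccccc1)Oc1ccc2c(c1)O[C@H](c1ccc(OCc3ccccc3)c(OCc3ccccc3)c1)[C@@H](OC(C)=O)[C@@H]2c1c(OCc3ccccc3)c(Br)c2c(c1OCc1ccccc1)C[C@@H](O)[C@H](c1ccc(OCc3ccccc3)c(OCc3ccccc3)c1)O2
F4 | step 10 | (2R,3R,4R)-3-O-acetyl-4-benzylthio-7,3',4'-tris(benzyloxy)flavan-3-ol (2,3-trans-3,4-trans) | C(c1ccccc1)S[C@@H]1c2ccc(OCc3ccccc3)cc2O[C@H](c2ccc(OCc3ccccc3)c(OCc3ccccc3)c2)[C@H]1OC(C)=O
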